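**Strategy.** The oxolane is cut at O1–C5, the bond between the oxygen on the ring B carbinol carbon C2 and the carbon C5 that carries ring A. Iodoetherification of a syn homopropargylic alcohol in the 5-endo-dig mode forms this bond and the ring in one operation and leaves iodine on C4 as the handle for the C4 methyl; the resulting C4=C5 enol ether is later hydrogenated from the face away from the cis C2 aryl and C3 methyl groups. The substrate is a (1S,2R)-configured 1,4-diaryl-2-methylbut-3-yn-1-ol made by an Evans syn aldol. The aryloxypropanol side chain is added last.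

Key step: step 8

Labels: oxolane atoms are O1, C2 (bears ring B, the 4-oxy-3-methoxyphenyl ring), C3 and C4 (each bears a methyl), C5 (bears ring A, a 3,4-dimethoxyphenyl ring); ring C is the 3,4-dimethoxyphenyl ring of the side chain.

Assumption: methylzinc chloride, the aryl Grignard reagent and the Ohira–Bestmann reagent are bought as solutions or neat, and Zn(BH4)2 is used as a pre-made ethereal solution. Alkoxides that are only protonated on work-up are not numbered.

**Route**

Step 1
Reactants: 1 (S)-4-benzyl-3-propionyloxazolidin-2-one; 2 4-(benzyloxy)-3-methoxybenzaldehyde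
Product: 5 (S)-4-benzyl-3-[(2S,3S)-3-(4-benzyloxy-3-methoxyphenyl)-3-hydroxy-2-methylpropanoyl]oxazolidin-2-one, via dibutylboron Z-enolate of the imide 3 (not isolated), via dibutylboron aldolate 4 (not isolated)
Conditions: Bu2BOTf, iPr2NEt, CH2Cl2, −78 → 0 °C; then 2, −78 → 0 °C; then pH 7 buffer, MeOH, 30% H2O2, 0 °C
Reagents that add atoms: none
Why: Evans boron aldol, in which the Z-enolate reacts through a closed Zimmerman–Traxler chair while the auxiliary benzyl group blocks one enolate face, should set the (2S,3S) syn pair that becomes C3 and C2 of the oxolane.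

Step 2
Reactants: 5 (S)-4-benzyl-3-[(2S,3S)-3-(4-benzyloxy-3-methoxyphenyl)-3-hydroxy-2-methylpropanoyl]oxazolidin-2-one
Product: 6 (S)-4-benzyl-3-[(2S,3S)-3-(4-benzyloxy-3-methoxyphenyl)-3-(tert-butyldimethylsilyloxy)-2-methylpropanoyl]oxazolidin-2-one
Conditions: TBSOTf, 2,6-lutidine, CH2Cl2, 0 °C
Reagents that add atoms: tert-butyldimethylsilyl trifluoromethanesulfonate, CC(C)(C)[Si](C)(C)OS(=O)(=O)C(F)(F)F
Why: Silylation of the secondary benzylic alcohol with a silyl triflate and a hindered pyridine base is fast at 0 °C, touches no stereocentre and blocks retro-aldol and β-elimination in the steps that follow.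

Step 3
Reactants: 6 (S)-4-benzyl-3-[(2S,3S)-3-(4-benzyloxy-3-methoxyphenyl)-3-(tert-butyldimethylsilyloxy)-2-methylpropanoyl]oxazolidin-2-one
Product: 7 (2R,3S)-3-(4-benzyloxy-3-methoxyphenyl)-3-(tert-butyldimethylsilyloxy)-2-methylpropan-1-ol
Conditions: LiBH4, H2O (1 equiv), Et2O, 0 °C
Reagents that add atoms: none
Why: Reductive cleavage of the N-acyl oxazolidinone by LiBH4 attacks the exocyclic carbonyl and releases the primary alcohol without epimerising the α-carbon or touching the silyl and benzyl ethers (the descriptor at C2 changes only through priority rules).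

Step 4
Reactants: 7 (2R,3S)-3-(4-benzyloxy-3-methoxyphenyl)-3-(tert-butyldimethylsilyloxy)-2-methylpropan-1-ol
Product: 8 (2S,3S)-3-(4-benzyloxy-3-methoxyphenyl)-3-(tert-butyldimethylsilyloxy)-2-methylpropanal
Conditions: TEMPO (cat.), PhI(OAc)2, CH2Cl2, rt
Reagents that add atoms: none
Why: The TEMPO-catalysed oxidation with PhI(OAc)2 stops at the aldehyde under nearly neutral conditions, so the α-methyl stereocentre should not epimerise.

Step 5
Reactants: 8 (2S,3S)-3-(4-benzyloxy-3-methoxyphenyl)-3-(tert-butyldimethylsilyloxy)-2-methylpropanal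
Product: 9 tert-butyl{[(1S,2R)-1-(4-benzyloxy-3-methoxyphenyl)-2-methylbut-3-yn-1-yl]oxy}dimethylsilane
Conditions: dimethyl (1-diazo-2-oxopropyl)phosphonate, K2CO3, MeOH, 0 °C → rt
Reagents that add atoms: dimethyl (1-diazo-2-oxopropyl)phosphonate, COP(=O)(OC)C(=[N+]=[N-])C(C)=O
Why: Seyferth–Gilbert homologation in the Ohira–Bestmann variant converts the aldehyde into the terminal alkyne through a diazoalkene and 1,2-hydride shift under carbonate conditions mild enough to keep the α-stereocentre.

Step 6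
Reactants: 9 tert-butyl{[(1S,2R)-1-(4-benzyloxy-3-methoxyphenyl)-2-methylbut-3-yn-1-yl]oxy}dimethylsilane; 10 4-iodo-1,2-dimethoxybenzene
Product: 11 tert-butyl{[(1S,2R)-1-(4-benzyloxy-3-methoxyphenyl)-4-(3,4-dimethoxyphenyl)-2-methylbut-3-yn-1-yl]oxy}dimethylsilane
Conditions: PdCl2(PPh3)2 (cat.), CuI (cat.), Et3N, THF, rt
Reagents that add atoms: none
Why: Sonogashira coupling of a terminal alkyne with an aryl iodide runs at room temperature and installs ring A on the alkyne without affecting the silyl ether, the benzyl ether or either stereocentre.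

Step 7
Reactants: 11 tert-butyl{[(1S,2R)-1-(4-benzyloxy-3-methoxyphenyl)-4-(3,4-dimethoxyphenyl)-2-methylbut-3-yn-1-yl]oxy}dimethylsilane
Product: 12 (1S,2R)-1-(4-benzyloxy-3-methoxyphenyl)-4-(3,4-dimethoxyphenyl)-2-methylbut-3-yn-1-ol
Conditions: Bu4NF, THF, 0 °C → rt
Reagents that add atoms: none
Why: Fluoride cleaves the Si–O bond selectively, and the non-acidic medium avoids ionisation of the electron-rich benzylic carbinol.

Step 8
Reactants: 12 (1S,2R)-1-(4-benzyloxy-3-methoxyphenyl)-4-(3,4-dimethoxyphenyl)-2-methylbut-3-yn-1-ol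
Product: 13 (2S,3S)-2-(4-benzyloxy-3-methoxyphenyl)-5-(3,4-dimethoxyphenyl)-4-iodo-3-methyl-2,3-dihydrofuran
Conditions: I2, NaHCO3, MeCN, 0 °C, dark
Reagents that add atoms: iodine, [I][I]
Why: Iodine forms an iodonium species on the alkyne in which positive charge sits best on the carbon bonded to the electron-rich ring A; the carbinol oxygen attacks that carbon anti to iodine and bicarbonate takes the proton, giving the O1–C5 bond and a C4–I vinyl iodide. The closest known reaction type is the iodine/bicarbonate cyclisation of 4-aryl-but-3-yn-1-ols to 3-iodo-4,5-dihydrofurans. The oxolane ring (O1, C2, C3, C4, C5) closes in the 5-endo-dig mode. No new stereocentre is formed, and C2 and C3 take no part in bond changes, so they keep the aldol configuration (the C3 descriptor becomes S only because iodine raises the priority of C4). The selectivity needed is 5-endo over 4-exo closure and alkyne over arene iodination; the first is secured by aryl stabilisation of charge at C5 and the strain of the alternative oxetane, the second by using iodine without oxidant or strong acid at 0 °C.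

Step 9
Reactants: 13 (2S,3S)-2-(4-benzyloxy-3-methoxyphenyl)-5-(3,4-dimethoxyphenyl)-4-iodo-3-methyl-2,3-dihydrofuran
Product: 14 (2S,3R)-2-(4-benzyloxy-3-methoxyphenyl)-5-(3,4-dimethoxyphenyl)-3,4-dimethyl-2,3-dihydrofuran
Conditions: MeZnCl, Pd(PPh3)4 (cat.), THF, rt → 50 °C
Reagents that add atoms: methylzinc chloride, C[Zn]Cl
Why: Negishi coupling (oxidative addition of zerovalent palladium into the vinyl C–I bond, transmetallation from zinc, reductive elimination) installs the C4 methyl under neutral conditions that spare the acid-labile enol ether.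

Step 10
Reactants: 14 (2S,3R)-2-(4-benzyloxy-3-methoxyphenyl)-5-(3,4-dimethoxyphenyl)-3,4-dimethyl-2,3-dihydrofuran
Product: 16 4-[(2S,3R,4S,5R)-5-(3,4-dimethoxyphenyl)-3,4-dimethyloxolan-2-yl]-2-methoxyphenol, via debenzylated dihydrofuran phenol 15 (not isolated)
Conditions: H2 (1 atm), Pd/C, EtOAc, rt
Reagents that add atoms: none
Why: Heterogeneous hydrogenation delivers both hydrogens syn to the C4=C5 enol ether from the ring face opposite the cis C2 aryl and C3 methyl groups, which should set C4 (S) and C5 (R) and so the all-cis ring, while the same catalyst removes the aryl benzyl ether by hydrogenolysis.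

Step 11
Reactants: 16 4-[(2S,3R,4S,5R)-5-(3,4-dimethoxyphenyl)-3,4-dimethyloxolan-2-yl]-2-methoxyphenol; 17 methyl (R)-lactate
Product: 18 methyl (2S)-2-{4-[(2S,3R,4S,5R)-5-(3,4-dimethoxyphenyl)-3,4-dimethyloxolan-2-yl]-2-methoxyphenoxy}propanoate
Conditions: PPh3, DIAD, THF, 0 °C → rt
Reagents that add atoms: none
Why: In the Mitsunobu etherification the phenol displaces the activated lactate hydroxyl by SN2 with inversion, which should give the (S)-2-aryloxypropanoate under neutral conditions that leave the benzylic oxolane centres alone.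

Step 12
Reactants: 18 methyl (2S)-2-{4-[(2S,3R,4S,5R)-5-(3,4-dimethoxyphenyl)-3,4-dimethyloxolan-2-yl]-2-methoxyphenoxy}propanoate
Product: 19 (2S)-2-{4-[(2S,3R,4S,5R)-5-(3,4-dimethoxyphenyl)-3,4-dimethyloxolan-2-yl]-2-methoxyphenoxy}-N-methoxy-N-methylpropanamide
Conditions: MeNHOMe·HCl, iPrMgCl, THF, −20 → 0 °C
Reagents that add atoms: N,O-dimethylhydroxylamine hydrochloride, CNOC.Cl
Why: Aminolysis of the ester by the chloromagnesium amide of N,O-dimethylhydroxylamine gives the Weinreb amide at a temperature low enough to keep the α-aryloxy stereocentre.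

Step 13
Reactants: 19 (2S)-2-{4-[(2S,3R,4S,5R)-5-(3,4-dimethoxyphenyl)-3,4-dimethyloxolan-2-yl]-2-methoxyphenoxy}-N-methoxy-N-methylpropanamide; 20 3,4-dimethoxyphenylmagnesium bromide
Product: 22 (2S)-1-(3,4-dimethoxyphenyl)-2-{4-[(2S,3R,4S,5R)-5-(3,4-dimethoxyphenyl)-3,4-dimethyloxolan-2-yl]-2-methoxyphenoxy}propan-1-one, via bromomagnesium hemiaminal chelate 21 (not isolated)
Conditions: THF, 0 °C; then pH 7 phosphate buffer
Reagents that add atoms: none
Why: In the Weinreb ketone synthesis the aryl Grignard adds once to give a stable magnesium chelate that collapses to the ketone only on quench, which prevents over-addition and keeps the α-carbon from enolising until work-up.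

Step 14
Reactants: 22 (2S)-1-(3,4-dimethoxyphenyl)-2-{4-[(2S,3R,4S,5R)-5-(3,4-dimethoxyphenyl)-3,4-dimethyloxolan-2-yl]-2-methoxyphenoxy}propan-1-one
Product: 23 (1R,2S)-1-(3,4-dimethoxyphenyl)-2-{4-[(2S,3R,4S,5R)-5-(3,4-dimethoxyphenyl)-3,4-dimethyloxolan-2-yl]-2-methoxyphenoxy}propan-1-ol
Conditions: Zn(BH4)2, Et2O, −20 → 0 °C
Reagents that add atoms: none
Why: In this chelation-controlled (Cram chelate) reduction zinc bridges the carbonyl and aryloxy oxygens and hydride attacks from the side of the α-hydrogen, which should give the (1R,2S) erythro alcohol.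

**Compound list**

1 | (S)-4-benzyl-3-propionyloxazolidin-2-one | CCC(=O)N1[C@@H](Cc2ccccc2)COC1=O | starting material
2 | 4-(benzyloxy)-3-methoxybenzaldehyde | COc1cc(C=O)ccc1OCc1ccccc1 | starting material
3 | (S)-4-benzyl-3-[(Z)-1-(dibutylboryloxy)prop-1-enyl]oxazolidin-2-one | C/C=C(\OB(CCCC)CCCC)N1[C@@H](Cc2ccccc2)COC1=O | intermediate (not isolated)
4 | O-dibutylboryl derivative of aldol adduct 5 | COc1cc(ccc1OCc1ccccc1)[C@@H](OB(CCCC)CCCC)[C@H](C)C(=O)N1[C@@H](Cc2ccccc2)COC1=O | intermediate (not isolated)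
5 | (S)-4-benzyl-3-[(2S,3S)-3-(4-benzyloxy-3-methoxyphenyl)-3-hydroxy-2-methylpropanoyl]oxazolidin-2-one | COc1cc(ccc1OCc1ccccc1)[C@@H](O)[C@H](C)C(=O)N1[C@@H](Cc2ccccc2)COC1=O | intermediate
6 | (S)-4-benzyl-3-[(2S,3S)-3-(4-benzyloxy-3-methoxyphenyl)-3-(tert-butyldimethylsilyloxy)-2-methylpropanoyl]oxazolidin-2-one | COc1cc(ccc1OCc1ccccc1)[C@@H](O[Si](C)(C)C(C)(C)C)[C@H](C)C(=O)N1[C@@H](Cc2ccccc2)COC1=O | intermediate
7 | (2R,3S)-3-(4-benzyloxy-3-methoxyphenyl)-3-(tert-butyldimethylsilyloxy)-2-methylpropan-1-ol | COc1cc(ccc1OCc1ccccc1)[C@@H](O[Si](C)(C)C(C)(C)C)[C@H](C)CO | intermediate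
8 | (2S,3S)-3-(4-benzyloxy-3-methoxyphenyl)-3-(tert-butyldimethylsilyloxy)-2-methylpropanal | COc1cc(ccc1OCc1ccccc1)[C@@H](O[Si](C)(C)C(C)(C)C)[C@H](C)C=O | intermediate
9 | tert-butyl{[(1S,2R)-1-(4-benzyloxy-3-methoxyphenyl)-2-methylbut-3-yn-1-yl]oxy}dimethylsilane | COc1cc(ccc1OCc1ccccc1)[C@@H](O[Si](C)(C)C(C)(C)C)[C@H](C)C#C | intermediate
10 | 4-iodo-1,2-dimethoxybenzene | Ic1ccc(OC)c(OC)c1 | starting material
11 | tert-butyl{[(1S,2R)-1-(4-benzyloxy-3-methoxyphenyl)-4-(3,4-dimethoxyphenyl)-2-methylbut-3-yn-1-yl]oxy}dimethylsilane | COc1cc(ccc1OCc1ccccc1)[C@@H](O[Si](C)(C)C(C)(C)C)[C@H](C)C#Cc1ccc(OC)c(OC)c1 | intermediate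
12 | (1S,2R)-1-(4-benzyloxy-3-methoxyphenyl)-4-(3,4-dimethoxyphenyl)-2-methylbut-3-yn-1-ol | COc1cc(ccc1OCc1ccccc1)[C@@H](O)[C@H](C)C#Cc1ccc(OC)c(OC)c1 | intermediate (key-step precursor)
13 | (2S,3S)-2-(4-benzyloxy-3-methoxyphenyl)-5-(3,4-dimethoxyphenyl)-4-iodo-3-methyl-2,3-dihydrofuran | IC1=C(c2ccc(OC)c(OC)c2)O[C@H](c2ccc(OCc3ccccc3)c(OC)c2)[C@@H]1C | intermediate (key-step product)
14 | (2S,3R)-2-(4-benzyloxy-3-methoxyphenyl)-5-(3,4-dimethoxyphenyl)-3,4-dimethyl-2,3-dihydrofuran | COc1cc(ccc1OCc1ccccc1)[C@H]1OC(c2ccc(OC)c(OC)c2)=C(C)[C@H]1C | intermediate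
15 | 4-[(2S,3R)-5-(3,4-dimethoxyphenyl)-3,4-dimethyl-2,3-dihydrofuran-2-yl]-2-methoxyphenol | COc1cc(ccc1O)[C@H]1OC(c2ccc(OC)c(OC)c2)=C(C)[C@H]1C | intermediate (not isolated)
16 | 4-[(2S,3R,4S,5R)-5-(3,4-dimethoxyphenyl)-3,4-dimethyloxolan-2-yl]-2-methoxyphenol | COc1cc(ccc1O)[C@H]1O[C@@H](c2ccc(OC)c(OC)c2)[C@@H](C)[C@H]1C | intermediate
17 | methyl (R)-lactate | C[C@@H](O)C(=O)OC | starting material
18 | methyl (2S)-2-{4-[(2S,3R,4S,5R)-5-(3,4-dimethoxyphenyl)-3,4-dimethyloxolan-2-yl]-2-methoxyphenoxy}propanoate | COC(=O)[C@H](C)Oc1ccc(cc1OC)[C@H]1O[C@@H](c2ccc(OC)c(OC)c2)[C@@H](C)[C@H]1C | intermediate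
19 | (2S)-2-{4-[(2S,3R,4S,5R)-5-(3,4-dimethoxyphenyl)-3,4-dimethyloxolan-2-yl]-2-methoxyphenoxy}-N-methoxy-N-methylpropanamide | CON(C)C(=O)[C@H](C)Oc1ccc(cc1OC)[C@H]1O[C@@H](c2ccc(OC)c(OC)c2)[C@@H](C)[C@H]1C | intermediate
20 | 3,4-dimethoxyphenylmagnesium bromide | COc1ccc([Mg]Br)cc1OC | starting material
21 | bromomagnesium alkoxide of the tetrahedral N-methoxy-N-methyl hemiaminal from 19 and 20 (new carbon undefined) | CON(C)C(O[Mg]Br)(c1ccc(OC)c(OC)c1)[C@H](C)Oc1ccc(cc1OC)[C@H]1O[C@@H](c2ccc(OC)c(OC)c2)[C@@H](C)[C@H]1C | intermediate (not isolated)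
22 | (2S)-1-(3,4-dimethoxyphenyl)-2-{4-[(2S,3R,4S,5R)-5-(3,4-dimethoxyphenyl)-3,4-dimethyloxolan-2-yl]-2-methoxyphenoxy}propan-1-one | COc1ccc(cc1OC)C(=O)[C@H](C)Oc1ccc(cc1OC)[C@H]1O[C@@H](c2ccc(OC)c(OC)c2)[C@@H](C)[C@H]1C | intermediate
23 | (1R,2S)-1-(3,4-dimethoxyphenyl)-2-{4-[(2S,3R,4S,5R)-5-(3,4-dimethoxyphenyl)-3,4-dimethyloxolan-2-yl]-2-methoxyphenoxy}propan-1-ol | COc1ccc([C@@H](O)[C@H](C)Oc2ccc([C@H]3O[C@@H](c4ccc(OC)c(OC)c4)[C@@H](C)[C@H]3C)cc2OC)cc1OC | target

**Totals and risks**

Total step count: 14. Longest linear sequence: 14 steps (from 1 and 2 to 23); compounds 10, 17 and 20 enter as purchased building blocks.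

The three steps most likely to fail:

1. Step 8 (ring closure). The electrophile may do more than one job: iodination of the electron-rich rings, oxidative aromatisation of the new ring, or acid-induced breakdown of the iodo enol ether while it forms. The fallback separates ring closure from iodination and sets out from alkynol 12. Cycloisomerisation with catalytic AuCl(PPh3)/AgOSO2CF3 in toluene at room temperature (5-endo-dig hydroalkoxylation) should give (2S,3R)-2-(4-benzyloxy-3-methoxyphenyl)-5-(3,4-dimethoxyphenyl)-3-methyl-2,3-dihydrofuran F1. Treating this enol ether with N-iodosuccinimide and NaHCO3 in MeCN at −20 °C (iodination at C4, then loss of the C4 proton from the oxocarbenium ion) comes back to the route at 13.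

2. Step 10 (hydrogenation with debenzylation). Hydrogenolysis of the benzylic C2–O bond may open the ring, the double bond may migrate toward C3 before it is saturated and erode the C3 configuration, or the tetrasubstituted alkene may be reduced incompletely. The fallback decouples the two reductive events and sets out from 14. Hydrogenation over Rh/Al2O3 (H2, EtOAc, rt), a catalyst with little tendency toward C–O hydrogenolysis or alkene migration, should give (2S,3R,4S,5R)-2-(4-benzyloxy-3-methoxyphenyl)-5-(3,4-dimethoxyphenyl)-3,4-dimethyloxolane F2. The benzyl ether is then removed by transfer hydrogenolysis (Pd/C, cyclohexa-1,4-diene, EtOH, rt), which comes back to the route at 16.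

3. Step 14 (ketone reduction). The aryloxy oxygen may coordinate zinc only weakly, so that open-chain Felkin-type attack competes and the facial selectivity drops. The fallback replaces substrate control by catalyst control and sets out from ketone 22. CBS reduction with (R)-2-methyl-CBS-oxazaborolidine and BH3·SMe2 in toluene at −20 °C is expected to deliver hydride to the same carbonyl face, provided ring C acts as the large group, and leads directly to 23; no new compound arises (F0).

**Further compounds**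

F1 | step 8 | (2S,3R)-2-(4-benzyloxy-3-methoxyphenyl)-5-(3,4-dimethoxyphenyl)-3-methyl-2,3-dihydrofuran | COc1cc(ccc1OCc1ccccc1)[C@H]1OC(c2ccc(OC)c(OC)c2)=C[C@H]1C
F2 | step 10 | (2S,3R,4S,5R)-2-(4-benzyloxy-3-methoxyphenyl)-5-(3,4-dimethoxyphenyl)-3,4-dimethyloxolane | COc1cc(ccc1OCc1ccccc1)[C@H]1O[C@@H](c2ccc(OC)c(OC)c2)[C@@H](C)[C@H]1C
F0 | step 14 | none | none
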